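**Retrosynthetic overview**

1. The C2–C1' bond is cut first: the (2S)-flavanone comes from a 7-oxygenated chromone and an arylboronic acid by Rh-catalysed asymmetric 1,4-addition, which sets C2. Ring B (benzene) and rings A/C (benzopyranone) are bought, so the only ring to be made is the 2,2-dimethyl-dihydropyran, and it is made last.
2. That ring and both prenyl groups are taken apart together: the target comes from flavanone 12 plus isobutene. Compound 12 carries no C-prenyl group, only two O-(1,1-dimethylallyl) ethers (on O7 and O4') and a 3'-CH2OAc group.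
3. Enabling feature: the chroman oxygen O1 is a phenol oxygen. On one side it is flanked by C8 with its prenyl group (retron of an aromatic Claisen shift O→C). On the other it is flanked by C8a–C4a–C4H2, i.e. an o-quinone methide O1=C8a–C4a=C4H2, whose [4+2] partner isobutene supplies C3 and the gem-dimethyl carbon C2. Ring A repeats the OH(C7)/prenyl(C8) Claisen retron.
4. Building blocks: 7-hydroxychromone, 5-bromo-2-hydroxybenzyl alcohol, 2-methylbut-3-en-2-ol (source of both prenyl groups) and isobutene.

Key step: step 7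

Remark on the chemistry: the facial sense of step 5 is assigned by analogy with cyclic enones ((S)-biaryl bisphosphine, aryl to the Re face of C2). If a first run shows the opposite sense, the (R)-ligand is used and nothing else changes.

**Route**

Step 1
Reactants: 1 2-methylbut-3-en-2-ol
Product: 3 tert-butyl 2-methylbut-3-en-2-yl carbonate, via lithium 2-methylbut-3-en-2-olate 2 (not isolated)
Conditions: n-BuLi, THF, −78 to 0 °C; then Boc2O, 0 °C to rt
Reagents that add atoms: di-tert-butyl dicarbonate, CC(C)(C)OC(=O)OC(=O)OC(C)(C)C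
Why: O-acylation of a tertiary lithium alkoxide with Boc2O is the standard way to a tertiary allyl tert-butyl carbonate; no stereocentre is involved.

Step 2
Reactants: 4 7-hydroxy-4H-chromen-4-one; 3 tert-butyl 2-methylbut-3-en-2-yl carbonate
Product: 5 7-(2-methylbut-3-en-2-yloxy)-4H-chromen-4-one
Conditions: Pd(PPh3)4 (2 mol %), THF, 0 °C
Reagents that add atoms: none
Why: In this decarboxylative Tsuji–Trost O-allylation the phenoxide should attack the more substituted terminus of the 1,1-dimethyl-π-allyl-palladium complex under kinetic control at low temperature, giving the tertiary (reverse-prenyl) ether.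

Step 3
Reactants: 6 4-bromo-2-(hydroxymethyl)phenol; 3 tert-butyl 2-methylbut-3-en-2-yl carbonate
Product: 7 [5-bromo-2-(2-methylbut-3-en-2-yloxy)phenyl]methanol
Conditions: Pd(PPh3)4 (2 mol %), THF, 0 °C
Reagents that add atoms: none
Why: The same Tsuji–Trost O-allylation should be selective for the phenoxide over the benzylic alcohol, and the aryl bromide should not undergo oxidative addition at 0 °C.

Step 4
Reactants: 7 [5-bromo-2-(2-methylbut-3-en-2-yloxy)phenyl]methanol
Product: 10 [3-(hydroxymethyl)-4-(2-methylbut-3-en-2-yloxy)phenyl]boronic acid, via aryllithium lithium alkoxide 8 (not isolated), via lithium triisopropyl arylborate 9 (not isolated)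
Conditions: n-BuLi (2.2 equiv), THF, −78 °C; B(OiPr)3, −78 °C to rt; sat. aq NH4Cl
Reagents that add atoms: triisopropyl borate, CC(C)OB(OC(C)C)OC(C)C; water, O
Why: Deprotonation of the alcohol followed by bromine–lithium exchange and borate quench is a standard arylboronic acid synthesis; the tertiary allyl ether has no α-hydrogen for a Wittig shift, and the near-neutral work-up spares it.

Step 5
Reactants: 5 7-(2-methylbut-3-en-2-yloxy)-4H-chromen-4-one; 10 [3-(hydroxymethyl)-4-(2-methylbut-3-en-2-yloxy)phenyl]boronic acid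
Product: 11 (2S)-2-[3-(hydroxymethyl)-4-(2-methylbut-3-en-2-yloxy)phenyl]-7-(2-methylbut-3-en-2-yloxy)-2,3-dihydro-4H-chromen-4-one
Conditions: [Rh(OH)((S)-MeO-F12-BIPHEP)]2 (1.5 mol %), 10 (3 equiv), PhMe/H2O 10:1, 40 °C
Reagents that add atoms: none
Why: This is a base-free Rh(I)-catalysed asymmetric 1,4-addition (Hayashi–Miyaura type) of an arylboronic acid to a chromone, in which the C2-symmetric bisphosphine should direct aryl transfer to the Re face of C2 and so set (2S); the unactivated vinyl groups are not expected to compete with the enone for the aryl-rhodium species.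

Step 6
Reactants: 11 (2S)-2-[3-(hydroxymethyl)-4-(2-methylbut-3-en-2-yloxy)phenyl]-7-(2-methylbut-3-en-2-yloxy)-2,3-dihydro-4H-chromen-4-one
Product: 12 {5-[(2S)-7-(2-methylbut-3-en-2-yloxy)-4-oxo-3,4-dihydro-2H-chromen-2-yl]-2-(2-methylbut-3-en-2-yloxy)phenyl}methyl acetate
Conditions: Ac2O, pyridine, DMAP (cat.), CH2Cl2, 0 °C
Reagents that add atoms: acetic anhydride, CC(=O)OC(C)=O
Why: DMAP-catalysed acetylation of a primary benzylic alcohol is routine, and with no free phenol in the molecule the weak base should not open the flavanone or touch C2.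

Step 7
Reactants: 12 {5-[(2S)-7-(2-methylbut-3-en-2-yloxy)-4-oxo-3,4-dihydro-2H-chromen-2-yl]-2-(2-methylbut-3-en-2-yloxy)phenyl}methyl acetate; 13 2-methylpropene (isobutene)
Product: 16 (2S)-2-[2,2-dimethyl-8-(3-methylbut-2-en-1-yl)-3,4-dihydro-2H-chromen-6-yl]-7-hydroxy-8-(3-methylbut-2-en-1-yl)-2,3-dihydro-4H-chromen-4-one, via bis-Claisen phenol acetate 14 (not isolated), via ortho-quinone methide 15 (not isolated)
Conditions: isobutene (condensed, ca. 100 equiv), PhMe (0.01 M in 12), sealed steel autoclave, 130 °C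
Reagents that add atoms: none
Why: Two aromatic Claisen [3,3] shifts through chair transition states (O7→C8 on ring A; O4'→C5' on ring B, its only free ortho carbon) should turn both 1,1-dimethylallyl ethers into prenyl groups and free both phenols (14); the ring-B phenol, now ortho to CH2OAc, should then lose acetic acid by hydrogen-bond-assisted 1,4-elimination to give o-quinone methide 15, which isobutene takes up in an inverse-electron-demand hetero-Diels–Alder reaction. The closest known reactions are the thermal rearrangement of aryl 1,1-dimethylallyl ethers to ortho-prenylphenols, the thermolysis of o-hydroxybenzyl acetates to o-quinone methides, and the chroman-forming [4+2] of o-quinone methides with simple alkenes. The dihydropyran ring closes by intermolecular [4+2] cycloaddition (heterodiene O=C–C=CH2 plus C=C), forming C4–C3 and O1–C2 in one asynchronous step; no other ring is formed. No new stereocentre arises, and C2 of the flavanone is not involved; neutral aprotic conditions avoid the base-mediated retro-oxa-Michael opening that would scramble it. The step needs three selectivities: the cycloaddition regiochemistry follows polarisation (the CH2 terminus of isobutene bonds to the methide carbon, the cation-stabilising CMe2 carbon to oxygen), giving the 2,2-dimethyl pattern; ring-A selectivity for C8 over C6 rests on the known preference of 7-O-allyl and 7-O-propargyl ethers of 5-deoxychromanones for the angular position; and selectivity for isobutene over the internal prenyl groups and phenols rests on its large excess, its 1,1-disubstitution and the low stationary concentration of 15, which can form only after the Claisen shift has unmasked the phenol.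

**Compound list**

1 | 2-methylbut-3-en-2-ol | CC(C)(O)C=C | starting material
2 | lithium 2-methylbut-3-en-2-olate | [Li]OC(C)(C)C=C | intermediate
3 | tert-butyl 2-methylbut-3-en-2-yl carbonate | CC(C)(C)OC(=O)OC(C)(C)C=C | intermediate
4 | 7-hydroxy-4H-chromen-4-one | O=c1ccoc2cc(O)ccc12 | starting material
5 | 7-(2-methylbut-3-en-2-yloxy)-4H-chromen-4-one | C=CC(C)(C)Oc1ccc2c(c1)occc2=O | intermediate
6 | 4-bromo-2-(hydroxymethyl)phenol (5-bromo-2-hydroxybenzyl alcohol) | OCc1cc(Br)ccc1O | starting material
7 | [5-bromo-2-(2-methylbut-3-en-2-yloxy)phenyl]methanol | OCc1cc(Br)ccc1OC(C)(C)C=C | intermediate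
8 | lithium [5-lithio-2-(2-methylbut-3-en-2-yloxy)phenyl]methanolate | [Li]OCc1cc([Li])ccc1OC(C)(C)C=C | intermediate
9 | lithium triisopropoxy{3-[(lithiooxy)methyl]-4-(2-methylbut-3-en-2-yloxy)phenyl}borate | [Li+].[Li]OCc1cc(ccc1OC(C)(C)C=C)[B-](OC(C)C)(OC(C)C)OC(C)C | intermediate
10 | [3-(hydroxymethyl)-4-(2-methylbut-3-en-2-yloxy)phenyl]boronic acid | OCc1cc(B(O)O)ccc1OC(C)(C)C=C | intermediate
11 | (2S)-2-[3-(hydroxymethyl)-4-(2-methylbut-3-en-2-yloxy)phenyl]-7-(2-methylbut-3-en-2-yloxy)-2,3-dihydro-4H-chromen-4-one | C=CC(C)(C)Oc1ccc(cc1CO)[C@@H]2CC(=O)c3ccc(OC(C)(C)C=C)cc3O2 | intermediate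
12 | {5-[(2S)-7-(2-methylbut-3-en-2-yloxy)-4-oxo-3,4-dihydro-2H-chromen-2-yl]-2-(2-methylbut-3-en-2-yloxy)phenyl}methyl acetate | C=CC(C)(C)Oc1ccc(cc1COC(C)=O)[C@@H]2CC(=O)c3ccc(OC(C)(C)C=C)cc3O2 | intermediate
13 | 2-methylpropene (isobutene) | CC(C)=C | starting material
14 | {2-hydroxy-5-[(2S)-7-hydroxy-8-(3-methylbut-2-en-1-yl)-4-oxo-3,4-dihydro-2H-chromen-2-yl]-3-(3-methylbut-2-en-1-yl)phenyl}methyl acetate | CC(C)=CCc1cc(cc(COC(C)=O)c1O)[C@@H]2CC(=O)c3ccc(O)c(CC=C(C)C)c3O2 | intermediate
15 | (2S)-7-hydroxy-8-(3-methylbut-2-en-1-yl)-2-[3-methylidene-5-(3-methylbut-2-en-1-yl)-4-oxocyclohexa-1,5-dien-1-yl]-2,3-dihydro-4H-chromen-4-one (o-quinone methide) | CC(C)=CCC1=CC(=CC(=C)C1=O)[C@@H]2CC(=O)c3ccc(O)c(CC=C(C)C)c3O2 | intermediate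
16 | (2S)-2-[2,2-dimethyl-8-(3-methylbut-2-en-1-yl)-3,4-dihydro-2H-chromen-6-yl]-7-hydroxy-8-(3-methylbut-2-en-1-yl)-2,3-dihydro-4H-chromen-4-one | CC(C)=CCc1cc([C@@H]2CC(=O)c3ccc(O)c(CC=C(C)C)c3O2)cc2c1OC(C)(C)CC2 | target

**Step count and risks**

Total step count: 7. Longest linear sequence: 6 steps (steps 1, 3, 4, 5, 6, 7).

Steps most likely to fail:

1. Step 7. The o-quinone methide may be released faster than isobutene captures it, so that it is consumed by self-condensation and by benzylation of the free phenols; partition of the ring-A shift between C8 and C6 would add to the loss. The fallback closes the same ring last by the biomimetic acid-catalysed hydroalkoxylation of a prenyl group; it sets out from 7 (with 5 as coupling partner) and comes back at 16.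
   - Appel bromination of 7 (CBr4, PPh3, CH2Cl2, 0 °C) should give 4-bromo-2-(bromomethyl)-1-(2-methylbut-3-en-2-yloxy)benzene F1.
   - Copper-catalysed coupling of the benzylic bromide with 2-methylprop-1-enylmagnesium bromide (Li2CuCl4 cat., THF, −40 °C) should give 4-bromo-2-(3-methylbut-2-en-1-yl)-1-(2-methylbut-3-en-2-yloxy)benzene F2.
   - Bromine–lithium exchange and borylation as in step 4 (1.1 equiv n-BuLi) should give [3-(3-methylbut-2-en-1-yl)-4-(2-methylbut-3-en-2-yloxy)phenyl]boronic acid F3.
   - Addition of F3 to 5 under the conditions of step 5 should give (2S)-7-(2-methylbut-3-en-2-yloxy)-2-[3-(3-methylbut-2-en-1-yl)-4-(2-methylbut-3-en-2-yloxy)phenyl]-2,3-dihydro-4H-chromen-4-one F4.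
   - Heating (PhMe, 120 °C) should effect only the two Claisen shifts and give (2S)-7-hydroxy-2-[4-hydroxy-3,5-bis(3-methylbut-2-en-1-yl)phenyl]-8-(3-methylbut-2-en-1-yl)-2,3-dihydro-4H-chromen-4-one F5.
   - The 7-OH, more acidic and less hindered than the doubly flanked 4'-OH, should be silylated selectively (TBSCl, imidazole, DMF, 0 °C) to give the 7-O-tert-butyldimethylsilyl ether of the triprenyl flavanone F6.
   - Amberlyst 15 (CH2Cl2, rt) should close the dihydropyran ring by Markovnikov 6-endo attack of the 4'-OH on one of the two equivalent ring-B prenyl groups, giving the 7-O-tert-butyldimethylsilyl ether of the target F7.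
   - HF·pyridine (THF, 0 °C) should then give 16.

2. Step 5. Aryl transfer to the electron-rich 7-alkoxychromone may be slow with the bulky chiral bisphosphine complex, so that protodeboronation of 10 and incomplete facial control erode conversion and enantiopurity. The fallback replaces asymmetric catalysis by resolution; it sets out from 5 and 10 and comes back at 11.
   - Addition with the more active achiral catalyst [Rh(OH)(cod)]2 (dioxane/H2O, 40 °C) should give racemic 2-[3-(hydroxymethyl)-4-(2-methylbut-3-en-2-yloxy)phenyl]-7-(2-methylbut-3-en-2-yloxy)-2,3-dihydro-4H-chromen-4-one F8.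
   - Kinetic resolution by asymmetric transfer hydrogenation (RuCl(p-cymene)[TsDPEN], the antipode that reduces the (2R)-ketone faster, HCO2Na, H2O/EtOAc, rt, stopped near half conversion) should convert the unwanted enantiomer into (2R,4R)-2-[3-(hydroxymethyl)-4-(2-methylbut-3-en-2-yloxy)phenyl]-7-(2-methylbut-3-en-2-yloxy)-3,4-dihydro-2H-chromen-4-ol F9.
   - The unreduced (2S)-ketone 11 is then separated by chromatography.

3. Step 2. Pd(0) may re-ionise the branched ether of the acidic chromone phenol, so that the product leaks to the linear prenyl ether, which is useless for the later [3,3] shift. The fallback avoids π-allyl chemistry; it sets out from 4 and comes back at 5.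
   - Copper-catalysed O-alkylation with 3-chloro-3-methylbut-1-yne (DBU, CuCl2 cat., MeCN, 0 °C) should give 7-(2-methylbut-3-yn-2-yloxy)-4H-chromen-4-one F10.
   - Lindlar semi-hydrogenation (H2, Pd/CaCO3/Pb, quinoline, EtOAc) should give 5.

Further compounds
F1 | step 7 | 4-bromo-2-(bromomethyl)-1-(2-methylbut-3-en-2-yloxy)benzene | BrCc1cc(Br)ccc1OC(C)(C)C=C
F2 | step 7 | 4-bromo-2-(3-methylbut-2-en-1-yl)-1-(2-methylbut-3-en-2-yloxy)benzene | CC(C)=CCc1cc(Br)ccc1OC(C)(C)C=C
F3 | step 7 | [3-(3-methylbut-2-en-1-yl)-4-(2-methylbut-3-en-2-yloxy)phenyl]boronic acid | CC(C)=CCc1cc(B(O)O)ccc1OC(C)(C)C=C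
F4 | step 7 | (2S)-7-(2-methylbut-3-en-2-yloxy)-2-[3-(3-methylbut-2-en-1-yl)-4-(2-methylbut-3-en-2-yloxy)phenyl]-2,3-dihydro-4H-chromen-4-one | C=CC(C)(C)Oc1ccc(cc1CC=C(C)C)[C@@H]2CC(=O)c3ccc(OC(C)(C)C=C)cc3O2
F5 | step 7 | (2S)-7-hydroxy-2-[4-hydroxy-3,5-bis(3-methylbut-2-en-1-yl)phenyl]-8-(3-methylbut-2-en-1-yl)-2,3-dihydro-4H-chromen-4-one | CC(C)=CCc1cc(cc(CC=C(C)C)c1O)[C@@H]2CC(=O)c3ccc(O)c(CC=C(C)C)c3O2
F6 | step 7 | (2S)-7-[tert-butyl(dimethyl)silyl]oxy-2-[4-hydroxy-3,5-bis(3-methylbut-2-en-1-yl)phenyl]-8-(3-methylbut-2-en-1-yl)-2,3-dihydro-4H-chromen-4-one | CC(C)=CCc1cc(cc(CC=C(C)C)c1O)[C@@H]2CC(=O)c3ccc(O[Si](C)(C)C(C)(C)C)c(CC=C(C)C)c3O2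
F7 | step 7 | (2S)-7-[tert-butyl(dimethyl)silyl]oxy-2-[2,2-dimethyl-8-(3-methylbut-2-en-1-yl)-3,4-dihydro-2H-chromen-6-yl]-8-(3-methylbut-2-en-1-yl)-2,3-dihydro-4H-chromen-4-one | CC(C)=CCc1cc([C@@H]2CC(=O)c3ccc(O[Si](C)(C)C(C)(C)C)c(CC=C(C)C)c3O2)cc2c1OC(C)(C)CC2
F8 | step 5 | racemic 2-[3-(hydroxymethyl)-4-(2-methylbut-3-en-2-yloxy)phenyl]-7-(2-methylbut-3-en-2-yloxy)-2,3-dihydro-4H-chromen-4-one | C=CC(C)(C)Oc1ccc(cc1CO)C2CC(=O)c3ccc(OC(C)(C)C=C)cc3O2
F9 | step 5 | (2R,4R)-2-[3-(hydroxymethyl)-4-(2-methylbut-3-en-2-yloxy)phenyl]-7-(2-methylbut-3-en-2-yloxy)-3,4-dihydro-2H-chromen-4-ol | C=CC(C)(C)Oc1ccc(cc1CO)[C@H]2C[C@@H](O)c3ccc(OC(C)(C)C=C)cc3O2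
F10 | step 2 | 7-(2-methylbut-3-yn-2-yloxy)-4H-chromen-4-one | C#CC(C)(C)Oc1ccc2c(c1)occc2=O
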